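## Retrosynthetic overview

- **Feature:** ring A is a masked 2,3-dimethoxyhydroquinone. O1 on C8a lies para to 6-OH, OMe groups sit on C7 and C8, C4a holds the only carbon substituent, and C5 is CH. C6–C7–C8–C8a with their four oxygens map onto dimethyl squarate, and C4a=C5 maps onto a 1,1-disubstituted vinyl group.
- **Ring C, formed last:** the 2'-O-benzyl group is removed, then O1–C2 is disconnected (Mitsunobu) to a hydroquinone carrying the C4–C3–C2 chain as a primary alcohol.
- **Ring A:** C5–C6 is disconnected (thermal 4π opening, 6π closure) to a 4-alkenyl-4-hydroxycyclobutenone. C4a–C8a is then disconnected to a 2-lithioalkene plus dimethyl squarate.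
- **C3:** C3–C4 is disconnected by auxiliary-controlled alkylation of the ring-B arylacetyl imide with 2,3-dibromopropene. The acid comes from 2-hydroxy-3,4-dimethoxybenzaldehyde by benzylation and one-carbon homologation.
- **Ring order:** B (bought), then A (step 10), then C (step 12).

Key step: step 10

Remark (assumptions): isoflavan numbering is used throughout. The stereodescriptor at C3 reads as S (C2 > C1' > C4 > H). Compound 17 is carried as the mixture of carbinol epimers, because that carbon becomes the sp2 centre C8a.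

## Route

Step 1
Reactants: 1 2-hydroxy-3,4-dimethoxybenzaldehyde
Product: 2 2-(benzyloxy)-3,4-dimethoxybenzaldehyde
Conditions: BnBr, K2CO3, DMF, 60 °C
Reagents that add atoms: benzyl bromide, BrCc1ccccc1
Why: Williamson etherification of the only acidic OH; the benzyl group masks 2'-OH through the organolithium step, blocks its competing closure onto C2 in step 12 and leaves by neutral hydrogenolysis at the end.

Step 2
Reactants: 2 2-(benzyloxy)-3,4-dimethoxybenzaldehyde
Product: 3 2-(benzyloxy)-3,4-dimethoxy-β-methoxystyrene (E/Z mixture)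
Conditions: MeOCH2PPh3Cl, KOtBu, THF, 0 °C → rt
Reagents that add atoms: (methoxymethyl)triphenylphosphonium chloride, COC[P+](c1ccccc1)(c1ccccc1)c1ccccc1.[Cl-]
Why: Wittig methoxymethylenation of a non-enolisable aryl aldehyde adds the carbon that becomes C2, the former aldehyde carbon becoming C3, and the alkene geometry is irrelevant because it is lost in step 3.

Step 3
Reactants: 3 2-(benzyloxy)-3,4-dimethoxy-β-methoxystyrene
Product: 4 [2-(benzyloxy)-3,4-dimethoxyphenyl]acetaldehyde
Conditions: 2 M aq HCl, THF, 45 °C; crude product used at once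
Reagents that add atoms: water, O
Why: Acid-catalysed enol ether hydrolysis (C-protonation, hemiacetal collapse) leaves aryl benzyl and methyl ethers untouched, and the aldehyde is taken on directly because arylacetaldehydes tend to self-condense.

Step 4
Reactants: 4 [2-(benzyloxy)-3,4-dimethoxyphenyl]acetaldehyde
Product: 5 [2-(benzyloxy)-3,4-dimethoxyphenyl]acetic acid
Conditions: NaClO2, NaH2PO4, 2-methyl-2-butene, t-BuOH/H2O, 0 °C → rt
Reagents that add atoms: sodium chlorite, [Na+].[O-]Cl=O
Why: Pinnick oxidation is selective for the aldehyde, and the alkene scavenger removes HOCl before it can chlorinate the electron-rich ring.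

Step 5
Reactants: 5 [2-(benzyloxy)-3,4-dimethoxyphenyl]acetic acid; 6 (S)-4-benzyl-2-oxazolidinone
Product: 8 (4S)-4-benzyl-3-{[2-(benzyloxy)-3,4-dimethoxyphenyl]acetyl}-1,3-oxazolidin-2-one, via mixed pivalic anhydride 7 (not isolated)
Conditions: PivCl, Et3N, THF, 0 °C; then LiCl, 6, rt
Reagents that add atoms: none
Why: N-acylation of the oxazolidinone through a mixed anhydride (LiCl/Et3N variant) occurs at the less hindered arylacetyl carbonyl and avoids the ketene pathway of arylacetyl chlorides.

Step 6
Reactants: 8 (4S)-4-benzyl-3-{[2-(benzyloxy)-3,4-dimethoxyphenyl]acetyl}-1,3-oxazolidin-2-one; 9 2,3-dibromopropene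
Product: 11 (4S)-4-benzyl-3-{(2S)-2-[2-(benzyloxy)-3,4-dimethoxyphenyl]-4-bromopent-4-enoyl}-1,3-oxazolidin-2-one, via sodium (Z)-enolate 10 (not isolated)
Conditions: NaHMDS, THF, −78 °C; then 9, −78 → −40 °C
Reagents that add atoms: none
Why: Evans asymmetric alkylation: NaHMDS gives the chelated (Z)-enolate 10, whose face syn to the C4 benzyl group of the auxiliary is shielded, so the allylic C–Br of 9 (SN2, the vinylic bromide being inert) should be attacked from the open face and set C3 as S, the remaining α-H being kept from enolisation by allylic strain in the imide.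

Step 7
Reactants: 11 (4S)-4-benzyl-3-{(2S)-2-[2-(benzyloxy)-3,4-dimethoxyphenyl]-4-bromopent-4-enoyl}-1,3-oxazolidin-2-one
Product: 12 (2S)-2-[2-(benzyloxy)-3,4-dimethoxyphenyl]-4-bromopent-4-en-1-ol
Conditions: LiBH4, MeOH (1 equiv), Et2O, 0 °C
Reagents that add atoms: none
Why: Reductive cleavage of the N-acyloxazolidinone with LiBH4/MeOH delivers hydride to the exocyclic carbonyl faster than the imide can enolise, so C3 should keep its configuration, the vinyl bromide is inert and the auxiliary is released for recovery.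

Step 8
Reactants: 12 (2S)-2-[2-(benzyloxy)-3,4-dimethoxyphenyl]-4-bromopent-4-en-1-ol
Product: 13 (2S)-2-[2-(benzyloxy)-3,4-dimethoxyphenyl]-4-bromopent-4-en-1-yl tert-butyldimethylsilyl ether
Conditions: TBSCl, imidazole, CH2Cl2, rt
Reagents that add atoms: tert-butyldimethylsilyl chloride, CC(C)(C)[Si](C)(C)Cl
Why: Standard silylation of a primary alcohol removes the acidic proton before the lithiation and stops the C2 oxygen from trapping the ketene in step 10.

Step 9
Reactants: 13 (2S)-2-[2-(benzyloxy)-3,4-dimethoxyphenyl]-4-bromopent-4-en-1-yl tert-butyldimethylsilyl ether; 14 dimethyl squarate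
Product: 17 4-{(4S)-4-[2-(benzyloxy)-3,4-dimethoxyphenyl]-5-[(tert-butyldimethylsilyl)oxy]pent-1-en-2-yl}-4-hydroxy-2,3-dimethoxycyclobut-2-en-1-one (both carbinol epimers), via vinyllithium 15 (not isolated), via lithium alkoxide 16 (not isolated)
Conditions: t-BuLi (2 equiv), Et2O, −78 °C; cannulated into 14 (slight excess) in THF, −78 °C; aq NH4Cl, −78 °C
Reagents that add atoms: none
Why: Bromine–lithium exchange at −78 °C outruns deprotonation, and 1,2-addition of the organolithium to one of the two equivalent squarate carbonyls (inverse addition against double addition) forms C4a–C8a, the uncontrolled carbinol centre being of no consequence because it is destroyed in step 10.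

Step 10
Reactants: 17 4-{(4S)-4-[2-(benzyloxy)-3,4-dimethoxyphenyl]-5-[(tert-butyldimethylsilyl)oxy]pent-1-en-2-yl}-4-hydroxy-2,3-dimethoxycyclobut-2-en-1-one
Product: 20 5-{(2S)-2-[2-(benzyloxy)-3,4-dimethoxyphenyl]-3-[(tert-butyldimethylsilyl)oxy]propyl}-2,3-dimethoxybenzene-1,4-diol, via dienylketene 18 (not isolated), via cyclohexadienone 19 (not isolated)
Conditions: degassed p-xylene (0.02 M), reflux (138 °C), Ar
Reagents that add atoms: none
Why: This is the Moore-type thermal ring expansion of a squarate-derived 4-alkenyl-4-hydroxycyclobutenone: a conrotatory 4π electrocyclic opening cleaves the ring bond between the carbinol carbon (future C8a) and the carbonyl carbon (future C6) and gives dienylketene 18. Ring A then closes in a thermal disrotatory 6π electrocyclisation in which the ketene carbon C6 bonds to the alkene CH2 (C5), and the resulting cyclohexa-2,4-dienone 19 enolises to hydroquinone 20. The selectivity needed is torquoselectivity, and the substrate supplies it because the donor OH on the carbinol carbon rotates outward in both epimers of 17, so the alkenyl group turns inward and ends cis to the ketene. The substitution pattern follows from connectivity alone: the two squarate OMe groups become 7-OMe and 8-OMe, the carbinol oxygen sits on C8a, the former ketone oxygen becomes 6-OH and the chain sits on C4a. No stereocentre is formed, the carbinol centre vanishes on aromatisation, and C3 is insulated from the reacting π system by the C4 methylene and has no acidifying neighbour, so it should pass through unchanged. The silyl ether keeps the C2 oxygen from adding to the ketene, relief of ring strain and aromatisation drive the cascade forward, and air is excluded because 20 is a readily oxidised ubiquinol-type hydroquinone.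

Step 11
Reactants: 20 5-{(2S)-2-[2-(benzyloxy)-3,4-dimethoxyphenyl]-3-[(tert-butyldimethylsilyl)oxy]propyl}-2,3-dimethoxybenzene-1,4-diol
Product: 21 5-{(2S)-2-[2-(benzyloxy)-3,4-dimethoxyphenyl]-3-hydroxypropyl}-2,3-dimethoxybenzene-1,4-diol
Conditions: CSA (cat.), degassed MeOH/CH2Cl2, 0 °C → rt, Ar
Reagents that add atoms: none
Why: Acid-catalysed methanolysis of a primary TBS ether is chosen over basic fluoride because hydroquinone anions autoxidise, while benzyl and methyl ethers are inert to these conditions.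

Step 12
Reactants: 21 5-{(2S)-2-[2-(benzyloxy)-3,4-dimethoxyphenyl]-3-hydroxypropyl}-2,3-dimethoxybenzene-1,4-diol
Product: 23 (3S)-3-[2-(benzyloxy)-3,4-dimethoxyphenyl]-7,8-dimethoxy-3,4-dihydro-2H-chromen-6-ol, via oxyphosphonium zwitterion 22 (not isolated)
Conditions: PPh3, DIAD (slow addition), degassed THF (0.01 M), 0 °C → rt, Ar
Reagents that add atoms: none
Why: Intramolecular Mitsunobu etherification activates only the primary alcohol, and the oxygen on C8a displaces it in a 6-exo-tet SN2 at C2 (6-OH cannot reach C2, 2'-O is benzylated, C3 is not touched), slow addition of DIAD to excess phosphine keeping free azo ester away from the hydroquinone.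

Step 13
Reactants: 23 (3S)-3-[2-(benzyloxy)-3,4-dimethoxyphenyl]-7,8-dimethoxy-3,4-dihydro-2H-chromen-6-ol
Product: 24 (3S)-3-(2-hydroxy-3,4-dimethoxyphenyl)-7,8-dimethoxy-3,4-dihydro-2H-chromen-6-ol (CNP0416342.1)
Conditions: H2 (1 atm), 10% Pd/C, EtOAc/MeOH, rt
Reagents that add atoms: none
Why: Catalytic hydrogenolysis cleaves the only benzylic C–O bond (O1–C2 is not benzylic and nothing else is reducible), freeing 2'-OH under neutral conditions that cannot affect C3.

## Compound list

1 | 2-hydroxy-3,4-dimethoxybenzaldehyde | COc1ccc(C=O)c(O)c1OC | starting material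
2 | 2-(benzyloxy)-3,4-dimethoxybenzaldehyde | COc1ccc(C=O)c(OCc2ccccc2)c1OC | intermediate
3 | 2-(benzyloxy)-3,4-dimethoxy-β-methoxystyrene (E/Z mixture) | COC=Cc1ccc(OC)c(OC)c1OCc1ccccc1 | intermediate
4 | [2-(benzyloxy)-3,4-dimethoxyphenyl]acetaldehyde | O=CCc1ccc(OC)c(OC)c1OCc1ccccc1 | intermediate
5 | [2-(benzyloxy)-3,4-dimethoxyphenyl]acetic acid | OC(=O)Cc1ccc(OC)c(OC)c1OCc1ccccc1 | intermediate
6 | (S)-4-benzyl-2-oxazolidinone | O=C1OC[C@H](Cc2ccccc2)N1 | starting material
7 | [2-(benzyloxy)-3,4-dimethoxyphenyl]acetic pivalic anhydride (not isolated) | CC(C)(C)C(=O)OC(=O)Cc1ccc(OC)c(OC)c1OCc1ccccc1 | intermediate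
8 | (4S)-4-benzyl-3-{[2-(benzyloxy)-3,4-dimethoxyphenyl]acetyl}-1,3-oxazolidin-2-one | O=C1OC[C@H](Cc2ccccc2)N1C(=O)Cc1ccc(OC)c(OC)c1OCc1ccccc1 | intermediate
9 | 2,3-dibromopropene | C=C(Br)CBr | starting material
10 | sodium (Z)-enolate of 8 (not isolated) | [Na+].[O-]/C(=C\c1ccc(OC)c(OC)c1OCc1ccccc1)N1[C@@H](Cc2ccccc2)COC1=O | intermediate
11 | (4S)-4-benzyl-3-{(2S)-2-[2-(benzyloxy)-3,4-dimethoxyphenyl]-4-bromopent-4-enoyl}-1,3-oxazolidin-2-one | O=C1OC[C@H](Cc2ccccc2)N1C(=O)[C@@H](CC(Br)=C)c1ccc(OC)c(OC)c1OCc1ccccc1 | intermediate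
12 | (2S)-2-[2-(benzyloxy)-3,4-dimethoxyphenyl]-4-bromopent-4-en-1-ol | C=C(Br)C[C@H](CO)c1ccc(OC)c(OC)c1OCc1ccccc1 | intermediate
13 | (2S)-2-[2-(benzyloxy)-3,4-dimethoxyphenyl]-4-bromopent-4-en-1-yl tert-butyldimethylsilyl ether | C=C(Br)C[C@H](CO[Si](C)(C)C(C)(C)C)c1ccc(OC)c(OC)c1OCc1ccccc1 | intermediate
14 | dimethyl squarate (3,4-dimethoxycyclobut-3-ene-1,2-dione) | COC1=C(OC)C(=O)C1=O | starting material
15 | 2-lithioalkene from 13 (not isolated) | [Li]C(=C)C[C@H](CO[Si](C)(C)C(C)(C)C)c1ccc(OC)c(OC)c1OCc1ccccc1 | intermediate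
16 | lithium alkoxide of 17 (not isolated) | [Li+].COC1=C(OC)C([O-])(C(=C)C[C@H](CO[Si](C)(C)C(C)(C)C)c2ccc(OC)c(OC)c2OCc2ccccc2)C1=O | intermediate
17 | 4-{(4S)-4-[2-(benzyloxy)-3,4-dimethoxyphenyl]-5-[(tert-butyldimethylsilyl)oxy]pent-1-en-2-yl}-4-hydroxy-2,3-dimethoxycyclobut-2-en-1-one (both carbinol epimers) | COC1=C(OC)C(O)(C(=C)C[C@H](CO[Si](C)(C)C(C)(C)C)c2ccc(OC)c(OC)c2OCc2ccccc2)C1=O | intermediate
18 | (Z)-dienylketene, alkenyl group cis to the ketene (not isolated) | O=C=C(OC)/C(OC)=C(/O)C(=C)C[C@H](CO[Si](C)(C)C(C)(C)C)c1ccc(OC)c(OC)c1OCc1ccccc1 | intermediate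
19 | 4-hydroxy-2,3-dimethoxy-5-alkylcyclohexa-2,4-dien-1-one, keto tautomer of 20 (not isolated) | O=C1CC(C[C@H](CO[Si](C)(C)C(C)(C)C)c2ccc(OC)c(OC)c2OCc2ccccc2)=C(O)C(OC)=C1OC | intermediate
20 | 5-{(2S)-2-[2-(benzyloxy)-3,4-dimethoxyphenyl]-3-[(tert-butyldimethylsilyl)oxy]propyl}-2,3-dimethoxybenzene-1,4-diol | COc1c(O)cc(C[C@H](CO[Si](C)(C)C(C)(C)C)c2ccc(OC)c(OC)c2OCc2ccccc2)c(O)c1OC | intermediate
21 | 5-{(2S)-2-[2-(benzyloxy)-3,4-dimethoxyphenyl]-3-hydroxypropyl}-2,3-dimethoxybenzene-1,4-diol | COc1c(O)cc(C[C@H](CO)c2ccc(OC)c(OC)c2OCc2ccccc2)c(O)c1OC | intermediate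
22 | C2-oxyphosphonium / C8a-phenoxide zwitterion of 21 (not isolated) | COc1c(O)cc(C[C@H](CO[P+](c2ccccc2)(c2ccccc2)c2ccccc2)c2ccc(OC)c(OC)c2OCc2ccccc2)c([O-])c1OC | intermediate
23 | (3S)-3-[2-(benzyloxy)-3,4-dimethoxyphenyl]-7,8-dimethoxy-3,4-dihydro-2H-chromen-6-ol | COc1ccc([C@H]2COc3c(cc(O)c(OC)c3OC)C2)c(OCc2ccccc2)c1OC | intermediate
24 | (3S)-3-(2-hydroxy-3,4-dimethoxyphenyl)-7,8-dimethoxy-3,4-dihydro-2H-chromen-6-ol | COc1ccc([C@H]2COc3c(cc(O)c(OC)c3OC)C2)c(O)c1OC | target

## Step count

Total step count: 13. Longest linear sequence: 13 steps, from 1.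

## Steps most likely to fail

**Step 10.** Oxidation of the electron-rich hydroquinone by adventitious air, during the long heating and on silica, could leave a mixture of redox states that is hard to purify. Part of the ketene could also be lost through the wrong sense of rotation.

The fallback sets out from 17. The thermolysate is not purified but is stirred with Ag2O and K2CO3 in CH2Cl2. This should converge all ring-expanded material on the bench-stable 2-alkyl-5,6-dimethoxy-1,4-benzoquinone F1. After chromatography, quinone F1 is shaken with aqueous Na2S2O4 in Et2O directly before step 11, and the route is rejoined at 20.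

**Step 12.** Two processes could drain material. The azodicarboxylate could dehydrogenate the hydroquinone before the phosphine has consumed it, and 6-OH could undergo intermolecular O-alkylation.

The fallback avoids any azo reagent and sets out from 21. Appel bromination (CBr4, PPh3, CH2Cl2, 0 °C) leaves phenols alone and should give the primary bromide F2. An intramolecular Williamson closure by the oxygen on C8a (K2CO3, degassed acetone, high dilution, Ar) then returns to the route at 23.

**Step 9.** The coupling could be eroded in three ways: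
- proton transfer from the OCH2Ph group to t-BuLi or to the vinyllithium, followed by rearrangement of the resulting anion;
- premature protonation of the vinyllithium;
- a second addition to the squarate.

The fallback replaces the vinyl anion by an acetylide made by simple deprotonation, and sets out from 8.
- Enolate 10 is alkylated with propargyl bromide, under the same facial control, to the pentynoyl imide F3.
- LiBH4 gives the alkynol F4, and TBSCl/imidazole gives the silyl ether F5.
- n-BuLi (THF, −78 °C) gives the lithium acetylide F6, which adds to 14 and, after an NH4Cl quench, gives the 4-alkynyl-4-hydroxycyclobutenone F7.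
- Heating F7 in p-xylene triggers the alkynyl variant of the same thermal ring expansion, which delivers the quinone F1 directly.
- Reduction of F1 with aqueous Na2S2O4 rejoins the route at 20.

## Further compounds

F1 | step 10 | 2-{(2S)-2-[2-(benzyloxy)-3,4-dimethoxyphenyl]-3-[(tert-butyldimethylsilyl)oxy]propyl}-5,6-dimethoxycyclohexa-2,5-diene-1,4-dione | COC1=C(OC)C(=O)C(C[C@H](CO[Si](C)(C)C(C)(C)C)c2ccc(OC)c(OC)c2OCc2ccccc2)=CC1=O
F2 | step 12 | 5-{(2S)-2-[2-(benzyloxy)-3,4-dimethoxyphenyl]-3-bromopropyl}-2,3-dimethoxybenzene-1,4-diol | COc1c(O)cc(C[C@H](CBr)c2ccc(OC)c(OC)c2OCc2ccccc2)c(O)c1OC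
F3 | step 9 | (4S)-4-benzyl-3-{(2S)-2-[2-(benzyloxy)-3,4-dimethoxyphenyl]pent-4-ynoyl}-1,3-oxazolidin-2-one | O=C1OC[C@H](Cc2ccccc2)N1C(=O)[C@@H](CC#C)c1ccc(OC)c(OC)c1OCc1ccccc1
F4 | step 9 | (2S)-2-[2-(benzyloxy)-3,4-dimethoxyphenyl]pent-4-yn-1-ol | C#CC[C@H](CO)c1ccc(OC)c(OC)c1OCc1ccccc1
F5 | step 9 | (2S)-2-[2-(benzyloxy)-3,4-dimethoxyphenyl]pent-4-yn-1-yl tert-butyldimethylsilyl ether | C#CC[C@H](CO[Si](C)(C)C(C)(C)C)c1ccc(OC)c(OC)c1OCc1ccccc1
F6 | step 9 | lithium acetylide of F5 | [Li]C#CC[C@H](CO[Si](C)(C)C(C)(C)C)c1ccc(OC)c(OC)c1OCc1ccccc1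
F7 | step 9 | 4-{(4S)-4-[2-(benzyloxy)-3,4-dimethoxyphenyl]-5-[(tert-butyldimethylsilyl)oxy]pent-1-yn-1-yl}-4-hydroxy-2,3-dimethoxycyclobut-2-en-1-one (both carbinol epimers) | COC1=C(OC)C(O)(C#CC[C@H](CO[Si](C)(C)C(C)(C)C)c2ccc(OC)c(OC)c2OCc2ccccc2)C1=O
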